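**Retrosynthetic overview**

1. Rings A and B (the decalin) are made last and together. The target is opened to an all-E open-chain pentaenyl butenolide, which closes by one proton-initiated, head-to-tail bicyclization under a chiral acid (ring A, then ring B, ending by loss of H-9 to the C8=C9 alkene), as a terpene cyclase would do.
2. The butenolide ring is bought, not built: C16–C17 is cut by Suzuki coupling of a dienyl boronate with 4-bromofuran-2(5H)-one.
3. C15=C16 comes from a boron–Wittig reaction on an (E)-4-hydroxy-2-enal. Its C13=C14 bond and geometry come from a crossed aldol condensation of a C18 trienal with glyoxal mono(dimethyl acetal).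
4. The C18 trienal is cut at C11–C12 into (2E,6E)-farnesyl bromide and a three-carbon acetal Grignard reagent.
5. Ring order: butenolide (purchased, attached in the fifth step), then ring A and ring B in the sixth and last step. Numbering used: decalin C1–C10, chain C11–C16, hydroxymethyl C24, butenolide C17–C19 and C25.

Assumption: the (R)-configured binaphthol ligand of step 6 is taken to give the same facial sense as in its known cyclization of homofarnesol to (−)-ambrox (the (S)-ligand is used if the sense proves opposite), and product below 99% ee is upgraded by preparative chiral HPLC.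

**Route**

Step 1
Reactants: 1 (2E,6E)-farnesyl bromide; 2 2-(2-bromoethyl)-1,3-dioxolane
Product: 5 (5E,9E)-6,10,14-trimethylpentadeca-5,9,13-trienal, via Grignard reagent 3 (not isolated), via dioxolane 4 (not isolated)
Conditions: 2, Mg, THF, 25 °C; then 1, Li2CuCl4 (3 mol %), THF, −10 → 0 °C; then 2 M aq. HCl, THF, 23 °C
Reagents that add atoms: water, O
Why: Copper-catalysed Grignard–allylic bromide cross-coupling (Kochi type) joins C11 to C12 at the primary carbon with retention of both E-alkenes, and aqueous acid then hydrolyses the dioxolane to the aldehyde; no stereocentre is formed.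

Step 2
Reactants: 5 (5E,9E)-6,10,14-trimethylpentadeca-5,9,13-trienal; 6 2,2-dimethoxyacetaldehyde
Product: 7 (2E)-4,4-dimethoxy-2-[(3E,7E)-4,8,12-trimethyltrideca-3,7,11-trien-1-yl]but-2-enal
Conditions: 6 (60% in water, 3 equiv), pyrrolidine (20 mol %), propionic acid (20 mol %), i-PrOH, 45 °C, 5 added over 6 h
Reagents that add atoms: none
Why: Amine/acid-catalysed crossed aldol (Mannich-type) condensation, as in the known condensation of propanal with glyoxal monoacetals: the enamine of 5 attacks the very electrophilic, practically non-enolising aldehyde 6, and elimination under equilibrating conditions gives the E-enal (formyl group trans to C15), which fixes the C13=C14 geometry of the target.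

Step 3
Reactants: 7 (2E)-4,4-dimethoxy-2-[(3E,7E)-4,8,12-trimethyltrideca-3,7,11-trien-1-yl]but-2-enal
Product: 9 (2E,6E,10E)-3-(hydroxymethyl)-7,11,15-trimethylhexadeca-2,6,10,14-tetraenal, via allylic alcohol acetal 8 (not isolated)
Conditions: NaBH4, MeOH, 0 °C; then 1 M aq. citric acid, THF, 23 °C
Reagents that add atoms: water, O
Why: Chemoselective 1,2-reduction of the enal by NaBH4, then mild acid hydrolysis of the allylic dimethyl acetal as used for (E)-4-hydroxy-2-enals; the E-alkene keeps hydroxyl and aldehyde apart, so no lactol or furan forms and the C13=C14 geometry is kept.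

Step 4
Reactants: 9 (2E,6E,10E)-3-(hydroxymethyl)-7,11,15-trimethylhexadeca-2,6,10,14-tetraenal
Product: 10 (2E,4E)-5-(4,4,5,5-tetramethyl-1,3,2-dioxaborolan-2-yl)-2-[(3E,7E)-4,8,12-trimethyltrideca-3,7,11-trien-1-yl]penta-2,4-dien-1-ol
Conditions: bis(pinacolboryl)methane (2.3 equiv), lithium 2,2,6,6-tetramethylpiperidide (LiTMP, 2.3 equiv), THF, 0 °C; then 9, −78 °C → 23 °C
Reagents that add atoms: bis(4,4,5,5-tetramethyl-1,3,2-dioxaborolan-2-yl)methane, CC1(C)OB(CB2OC(C)(C)C(C)(C)O2)OC1(C)C
Why: Boron–Wittig olefination, in which the α-boryl carbanion adds 1,2 to the aldehyde and syn-elimination of lithium pinacolborate gives the trans (E) C15=C16 alkenyl boronate, one extra equivalent of carbanion being consumed by the hydroxyl.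

Step 5
Reactants: 10 (2E,4E)-5-(4,4,5,5-tetramethyl-1,3,2-dioxaborolan-2-yl)-2-[(3E,7E)-4,8,12-trimethyltrideca-3,7,11-trien-1-yl]penta-2,4-dien-1-ol; 11 4-bromofuran-2(5H)-one
Product: 12 4-[(1E,3E,7E,11E)-4-(hydroxymethyl)-8,12,16-trimethylheptadeca-1,3,7,11,15-pentaen-1-yl]furan-2(5H)-one
Conditions: Pd(PPh3)4 (5 mol %), K3PO4 (2 equiv), THF/H2O 10:1, 40 °C, dark
Reagents that add atoms: none
Why: Suzuki–Miyaura cross-coupling of the alkenyl boronate with the activated β-bromo enoate 11 forms the C16–C17 bond with retention of both alkene geometries and brings in the butenolide ring intact.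

Step 6
Reactants: 12 4-[(1E,3E,7E,11E)-4-(hydroxymethyl)-8,12,16-trimethylheptadeca-1,3,7,11,15-pentaen-1-yl]furan-2(5H)-one
Product: 13 4-[(1E,3E)-4-(hydroxymethyl)-6-[(4aS,8aS)-2,5,5,8a-tetramethyl-3,4,4a,5,6,7,8,8a-octahydronaphthalen-1-yl]hexa-1,3-dien-1-yl]furan-2(5H)-one (CNP0232848.5)
Conditions: (R)-2'-(2-fluorobenzyloxy)-[1,1'-binaphthalen]-2-ol (2.2 equiv), SnCl4 (2.0 equiv), CH2Cl2/toluene, −78 °C, 72 h; then CF3CO2H (10 equiv), SnCl4 (1.0 equiv), −78 °C, 24 h; aq. NaHCO3
Reagents that add atoms: none
Why: Proposed new method: the tin tetrachloride-activated hydroxyl proton of the (R)-binaphthol ligand is delivered to one face of the terminal isopropylidene group and ring A, then ring B, close through a chair–chair array by anti addition across the two E-trisubstituted alkenes (Stork–Eschenmoser course, setting 5S and 10S with H-5 and the C10 methyl trans), while the C13=C14 alkene, being part of a Lewis-acid-bound electron-poor trienyl lactone, cannot capture the C8 cation, which therefore ends by loss of the axial H-9 to the tetrasubstituted alkene, the CF3CO2H·SnCl4 stage driving the cascade to completion and equilibrating the alkene to this most substituted position; the closest known reaction type is the chiral Lewis-acid-assisted Brønsted acid (LBA) cation–olefin polycyclization of homofarnesol and homofarnesic acid to (−)-ambrox and (+)-sclareolide.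

**Compound list**

1 | (2E,6E)-farnesyl bromide [(2E,6E)-1-bromo-3,7,11-trimethyldodeca-2,6,10-triene] | CC(C)=CCC/C(C)=C/CC/C(C)=C/CBr | starting material
2 | 2-(2-bromoethyl)-1,3-dioxolane | BrCCC1OCCO1 | starting material
3 | [2-(1,3-dioxolan-2-yl)ethyl]magnesium bromide | Br[Mg]CCC1OCCO1 | intermediate
4 | 2-[(4E,8E)-5,9,13-trimethyltetradeca-4,8,12-trien-1-yl]-1,3-dioxolane | CC(C)=CCC/C(C)=C/CC/C(C)=C/CCCC1OCCO1 | intermediate
5 | (5E,9E)-6,10,14-trimethylpentadeca-5,9,13-trienal | CC(C)=CCC/C(C)=C/CC/C(C)=C/CCCC=O | intermediate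
6 | 2,2-dimethoxyacetaldehyde (glyoxal mono(dimethyl acetal)) | COC(OC)C=O | starting material
7 | (2E)-4,4-dimethoxy-2-[(3E,7E)-4,8,12-trimethyltrideca-3,7,11-trien-1-yl]but-2-enal | CC(C)=CCC/C(C)=C/CC/C(C)=C/CC/C(C=O)=C\C(OC)OC | intermediate
8 | (2E)-4,4-dimethoxy-2-[(3E,7E)-4,8,12-trimethyltrideca-3,7,11-trien-1-yl]but-2-en-1-ol | CC(C)=CCC/C(C)=C/CC/C(C)=C/CC/C(CO)=C\C(OC)OC | intermediate
9 | (2E,6E,10E)-3-(hydroxymethyl)-7,11,15-trimethylhexadeca-2,6,10,14-tetraenal | CC(C)=CCC/C(C)=C/CC/C(C)=C/CC/C(CO)=C\C=O | intermediate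
10 | (2E,4E)-5-(4,4,5,5-tetramethyl-1,3,2-dioxaborolan-2-yl)-2-[(3E,7E)-4,8,12-trimethyltrideca-3,7,11-trien-1-yl]penta-2,4-dien-1-ol | CC(C)=CCC/C(C)=C/CC/C(C)=C/CC/C(CO)=C\C=C\B1OC(C)(C)C(C)(C)O1 | intermediate
11 | 4-bromofuran-2(5H)-one | BrC1=CC(=O)OC1 | starting material
12 | 4-[(1E,3E,7E,11E)-4-(hydroxymethyl)-8,12,16-trimethylheptadeca-1,3,7,11,15-pentaen-1-yl]furan-2(5H)-one | CC(C)=CCC/C(C)=C/CC/C(C)=C/CC/C(CO)=C\C=C\C1=CC(=O)OC1 | intermediate
13 | 4-[(1E,3E)-4-(hydroxymethyl)-6-[(4aS,8aS)-2,5,5,8a-tetramethyl-3,4,4a,5,6,7,8,8a-octahydronaphthalen-1-yl]hexa-1,3-dien-1-yl]furan-2(5H)-one | CC1=C(CC/C(=C\C=C\C2=CC(=O)OC2)CO)[C@@]2(C)CCCC(C)(C)[C@@H]2CC1 | target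

**Step count and risks**

Total step count: 6. Longest linear sequence: 6 (1 → 5 → 7 → 9 → 10 → 12 → 13).

Steps most likely to fail:

Step 6 (bicyclization of 12). The risks are achiral background protonation through the free hydroxyl or the lactone (lower ee), incomplete closure of ring B, a mixture of C7, C8(17) and C8(9) alkenes, and E/Z drift of the trienyl lactone under acid. The fallback sets out from 9 and comes back at 13; it moves the ring-forming step ahead of the trienyl butenolide. Hydroxy enal 9, whose only other alkene is a deactivated enal, is cyclized with the same chiral acid and then CF3CO2H·SnCl4 to the bicyclic hydroxy enal F1. This is taken through the boron–Wittig reaction (bis(pinacolboryl)methane, LiTMP, THF) to the bicyclic dienyl boronate F2, and Suzuki coupling of that with 11 (Pd(PPh3)4, K3PO4, THF/H2O) gives 13 directly.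

Step 2 (crossed aldol condensation). The risks are self-condensation of 5, over-reaction of the product enal, and incomplete E-selectivity. The fallback sets out from 5 and comes back at 7; it replaces the catalytic condensation by a directed aldol through a metallated imine. Compound 5 is condensed with tert-butylamine (MgSO4, CH2Cl2) to the N-tert-butyl aldimine F3. This is deprotonated with lithium diisopropylamide (LDA, THF, −78 → 0 °C) to the lithium aza-enolate F4, which adds to anhydrous 6 at −78 °C to give the β-hydroxy imine F5 (mixture of diastereomers). Stirring with AcOH/NaOAc/H2O buffer hydrolyses the imine and eliminates water to give 7.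

Step 5 (Suzuki coupling). The risks are base-induced opening of bromobutenolide 11 or of the product, and protodeboronation of the dienyl boronate. The fallback sets out from 9 and comes back at 12; it forms the C16–C17 bond by a Heck reaction instead. Compound 9 is methylenated (Ph3PCH3Br, KOtBu, THF, 0 °C) to the dienol F6. This is coupled at its terminal carbon with 11 under weakly basic, boron-free conditions (Pd(OAc)2 5 mol %, n-Bu4NCl, NaHCO3, DMF, 60 °C) to give 12.

Further compounds

F1 | step 6 | (2E)-3-(hydroxymethyl)-5-[(4aS,8aS)-2,5,5,8a-tetramethyl-3,4,4a,5,6,7,8,8a-octahydronaphthalen-1-yl]pent-2-enal | CC1=C(CC/C(CO)=C\C=O)[C@@]2(C)CCCC(C)(C)[C@@H]2CC1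
F2 | step 6 | (2E,4E)-5-(4,4,5,5-tetramethyl-1,3,2-dioxaborolan-2-yl)-2-{2-[(4aS,8aS)-2,5,5,8a-tetramethyl-3,4,4a,5,6,7,8,8a-octahydronaphthalen-1-yl]ethyl}penta-2,4-dien-1-ol | CC1=C(CC/C(CO)=C\C=C\B3OC(C)(C)C(C)(C)O3)[C@@]2(C)CCCC(C)(C)[C@@H]2CC1
F3 | step 2 | (1E,5E,9E)-N-tert-butyl-6,10,14-trimethylpentadeca-5,9,13-trien-1-imine | CC(C)=CCC/C(C)=C/CC/C(C)=C/CCC/C=N/C(C)(C)C
F4 | step 2 | lithium N-tert-butyl-N-[(5E,9E)-6,10,14-trimethylpentadeca-1,5,9,13-tetraen-1-yl]amide (aza-enolate, C1=C2 geometry undefined) | CC(C)=CCC/C(C)=C/CC/C(C)=C/CCC=CN([Li])C(C)(C)C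
F5 | step 2 | N-tert-butyl imine of 3-hydroxy-4,4-dimethoxy-2-[(3E,7E)-4,8,12-trimethyltrideca-3,7,11-trien-1-yl]butanal (mixture of diastereomers at C2 and C3) | CC(C)=CCC/C(C)=C/CC/C(C)=C/CCC(/C=N/C(C)(C)C)C(O)C(OC)OC
F6 | step 5 | (2E)-2-[(3E,7E)-4,8,12-trimethyltrideca-3,7,11-trien-1-yl]penta-2,4-dien-1-ol | CC(C)=CCC/C(C)=C/CC/C(C)=C/CC/C(CO)=C\C=C
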